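## The problem

The target is (2R)-6-methyl-2-[(10Z)-nonadec-10-en-1-yl]-2,3-dihydro-4H-pyran-4-one (C25H44O2). It has one six-membered vinylogous-ester ring (O1, C2, C3, C4=O, C5=C6–CH3), one stereocentre (C2, R) and one isolated Z alkene in an unbranched C19 chain. C2 has no neighbouring stereocentre or directing group, so its configuration must come from a catalyst or the chiral pool; because it carries the chain, the step that sets C2 is naturally the step that joins chain and ring. The C2–O1 bond is β to the C4 ketone, so base, or acid with heat, can open the ring by retro-oxa-Michael reaction to an achiral dienone and close it again; C2 must therefore be set late and cold, and not meet enolising base afterwards. The Z alkene lies nine methylenes from the ring, beyond any substrate control; it forbids hydrogenation, thiyl or halogen radical chemistry and hot strong acid, and is better bought than made. The cheapest Z building blocks are the C18 oleyl compounds, whose alkene and tail match the target chain but which are one carbon short. The feature that the plan uses: ring atoms O1/C2–C6 are exactly those of the aromatic γ-pyrone 2-methyl-4H-pyran-4-one, with one carbon substituent added at its free oxygen-bound carbon (C2 of the target) and one hydrogen at C3, while the other oxygen-bound carbon (C6) already carries the methyl group that blocks it.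

## Retrosynthesis

Target 11 to silyl dienol ether 10. The C4 ketone and the C3–H bond are taken back to the 4-silyloxy-2H-pyran 10. No skeletal bond is cut. The point is that the enone is released by cold dilute acid only after C2 exists, so no metal dienolate of 11, which could open the ring, is ever warmed. The forward step must protonate C3 and remove silicon without opening the C2–O1 bond.

10 to pyrylium 9 and Grignard reagent 8. The bond cut is C2–C1′, between ring and chain. The neighbouring cuts (O1–C2, C2–C3) lead to aldehyde-based ring constructions in which the ring must be built and then closed. A cut one bond further out (C1′–C2′) would need a chiral ring fragment with a leaving group β to the ring oxygen. The chosen cut takes the whole ring, at its final oxidation level, from a flat, achiral aromatic cation, and the chain from a plain primary Grignard reagent; the only stereocentre is created in the same event. The forward reaction must add at C6 of 9 (the carbon that becomes C2 of 11) and not at its methyl-bearing C2 or at C4, must choose one face of C6, and must stop after one addition.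

9 to pyranone 7 to diketone 6 to enone 5. 9 is 7 silylated on the carbonyl oxygen. In 7 the bonds O1–C6 and C2–C3 are cut: the ring closes by attack of the enol oxygen of 6 on its β-methoxy enone carbon with loss of methanol, and 6 comes from C-acylation of the enolate of 5 with an acetyl donor. 5 has a single enolisable position, so the acylation has no regiochemical choice.

8 to bromide 4 to alcohol 3 to Grignard reagent 2 to bromide 1. The chain is cut at C1′–C2′. The C18 part, with the Z alkene in place, is commercial oleyl bromide 1, and the missing carbon is a one-carbon electrophile added to 2. This is preferred to building the alkene (Wittig or alkyne semi-reduction), which would add steps and put the Z purity at risk. The forward steps are a hydroxymethylation and a neutral bromination, neither of which touches an isolated alkene.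

## Roads not taken

Alternative 1: cut C2–C3 and O1–C6, the hetero-Diels–Alder disconnection most chemists would draw first. The forward key step is the enantioselective cycloaddition (in practice Mukaiyama aldol addition and acid closure) of (Z)-eicos-11-enal A1 with (E)-4-methoxy-2-(trimethylsilyloxy)penta-1,3-diene A2 under a chiral Lewis acid such as Ti(OiPr)4/BINOL.
- The ring is assembled from two acyclic pieces, and ring closure with loss of methanol is a separate acid-driven event after the stereocentre exists.
- A1 is an enolisable, air-sensitive long-chain aldehyde that needs a further redox or formylation step from the stable chain halide, and unbranched aliphatic aldehydes are the least selective substrates of this catalysis.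
- A2 is fully substituted at the terminus that must bond to oxygen, so the selectivity rests on an open aldol transition state rather than a concerted one.
- The step count is about equal, so this route is not rejected on length; it is kept as the fallback for the key step.

Alternative 2: cut O1–C6 only, with closure of a β-hydroxy ynone. Methyl (Z)-3-oxodocos-13-enoate A3 (two-carbon homologation of the commercial C20 acid) would be hydrogenated with RuCl2(BINAP) to methyl (3R,13Z)-3-hydroxydocos-13-enoate A4. About three operations (protection, amide formation, addition of propynyllithium and deprotection) would give (6R,16Z)-6-hydroxypentacos-16-en-2-yn-4-one A5, which Ph3PAuCl/AgOTf or mild base would close 6-endo-dig to the target.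
- The route is linear and at least six steps long, with the whole chain carried from the first step.
- The hydrogenation must spare the Z alkene.
- The stereocentre is made early as a β-oxygenated carbonyl compound and carried through an organolithium addition, where elimination or retro-aldol loss is possible.

Alternative 3: the same dearomatisation logic with hydride instead of carbon, cutting C2–H. Lateral lithiation of 2,6-dimethyl-4H-pyran-4-one A6 and alkylation with 1 would give 2-methyl-6-[(Z)-nonadec-10-enyl]-4H-pyran-4-one A7 in one step, the methyl carbon of A6 supplying the nineteenth chain carbon. The key step would be an enantioselective conjugate reduction of A7 with a chiral bisphosphine CuH catalyst (from Cu(OAc)2 and a hydrosilane).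
- It is the shortest plan on paper, but the two enone halves of A7 differ only as CH3 against CH2R.
- Nothing directs hydride to the chain-bearing carbon, and the smaller methyl side, the wrong one, should react at least as fast.
- In 7 the two oxygen-bound carbons differ as H against CH3, which is why the carbon nucleophile is paired with the methylpyranone.

Key step: step 4

Assumption: the reacting face of pyrylium 9 is chosen by the CuBr·SMe2/Ph-BPE catalyst enantiomer, by analogy with related N-acylpyridinium and chromone acceptors; the ligand is sold in both enantiomeric forms, and the one that delivers the alkyl group to the Re face of C6 of 9 is used.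

## Route

Step 1
Reactants: 1 (Z)-1-bromooctadec-9-ene (oleyl bromide, high-Z grade)
Product: 3 (Z)-nonadec-10-en-1-ol, via (Z)-octadec-9-enylmagnesium bromide 2 (not isolated)
Conditions: Mg, I2 (cat.), THF, 50 °C; dry (CH2O)n, 0 °C to rt; 1 M aq. HCl
Reagents that add atoms: formaldehyde (used as paraformaldehyde), C=O
Why: Grignard formation from a primary bromide and hydroxymethylation with formaldehyde is a classical one-carbon homologation; the isolated Z alkene is inert to magnesium and to the alkoxide, so the alkene geometry of 1 is carried through unchanged, and no stereocentre is formed.

Step 2
Reactants: 3 (Z)-nonadec-10-en-1-ol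
Product: 4 (Z)-1-bromononadec-10-ene
Conditions: CBr4, PPh3, CH2Cl2, 0 °C to rt
Reagents that add atoms: carbon tetrabromide, BrC(Br)(Br)Br
Why: Appel reaction; bromide displaces the alkoxyphosphonium group by SN2 under neutral conditions, with no acid or radical that could isomerise the Z alkene.

Step 3
Reactants: 5 (E)-4-methoxybut-3-en-2-one
Product: 7 2-methyl-4H-pyran-4-one, via (E)-1-methoxyhex-1-ene-3,5-dione 6 (not isolated)
Conditions: LiN(SiMe3)2 (2 equiv), 5 (2 equiv), THF, −78 °C; AcCl (1 equiv), −78 °C; 1 M aq. HCl; crude 6, CF3CO2H, CH2Cl2, rt
Reagents that add atoms: acetyl chloride, CC(=O)Cl
Why: The lithium enolate of 5, formed at its only enolisable position, is C-acylated by the acid chloride (Claisen-type acylation, the second equivalent of enolate taking up the acidic proton of 6); acid then drives 6-endo-trig attack of the enol oxygen on the β-methoxy enone and loss of methanol (addition–elimination) to give the aromatic pyranone.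

Step 4
Reactants: 4 (Z)-1-bromononadec-10-ene; 7 2-methyl-4H-pyran-4-one
Product: 11 (2R)-6-methyl-2-[(10Z)-nonadec-10-en-1-yl]-2,3-dihydro-4H-pyran-4-one, via (Z)-nonadec-10-enylmagnesium bromide 8 (not isolated), via 2-methyl-4-(trimethylsilyloxy)pyrylium triflate 9 (not isolated), via (2R)-4-(trimethylsilyloxy)-2H-pyran adduct 10 (not isolated)
Conditions: Mg, Et2O, reflux (4 to 8); Me3SiOTf, CH2Cl2, 0 °C (7 to 9); CuBr·SMe2 (5 mol %), Ph-BPE (6 mol %, the enantiomer that delivers (2R)-10), slow addition of 8, CH2Cl2/Et2O, −78 °C; MeOH, then 1 M aq. HCl, −78 to 0 °C
Reagents that add atoms: none
Why: Proposed new method: Me3SiOTf silylates the carbonyl oxygen of 7 to give the aromatic pyrylium 9, 8 transmetalates to the bisphosphine-bound monovalent copper, and the resulting chiral alkylcopper adds to C6 of 9 (π-complex, oxidative addition to a trivalent copper σ-allyl species, reductive elimination) to give the neutral silyl dienol ether 10, which cold dilute acid protonates at C3 and desilylates to 11. The closest known reaction type is the CuBr·SMe2/Ph-BPE-catalysed dearomative addition of Grignard reagents to N-acyl-4-methoxypyridinium ions, which gives 2-alkyl-2,3-dihydro-4-pyridones, next to the copper-catalysed conjugate addition of Grignard reagents to chromones and the uncatalysed addition of carbon nucleophiles to 4-silyloxypyrylium triflates; 9 is the oxygen counterpart of those pyridinium ions, planar and unhindered at the reacting carbon. No ring is closed, the ring O1/C2–C6 of 11 being that of 7. The single new stereocentre (C6 of 9, C2 of 11) is set by the catalyst alone: the C2-symmetric diphospholane must deliver the alkyl group to the Re face of C6. Regioselectivity is secured by the substrate, since C6 carries hydrogen whereas the other oxygen-bound carbon carries the methyl group and C4 the silyloxy group. Mono-addition is secured because 10 is an electron-rich dienol ether and no longer an acceptor, and the isolated Z alkene is inert to all reagents. Enantioselectivity needs the copper path to outrun direct attack of 8 on 9, which is served by slow addition of 8 at −78 °C, and it needs 10 to be hydrolysed cold before it can open to an achiral dienone and close again.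

## Compound list

1 | (Z)-1-bromooctadec-9-ene (oleyl bromide) | CCCCCCCC/C=C\CCCCCCCCBr | starting material
2 | (Z)-octadec-9-enylmagnesium bromide | CCCCCCCC/C=C\CCCCCCCC[Mg]Br | intermediate
3 | (Z)-nonadec-10-en-1-ol | CCCCCCCC/C=C\CCCCCCCCCO | intermediate
4 | (Z)-1-bromononadec-10-ene | CCCCCCCC/C=C\CCCCCCCCCBr | intermediate
5 | (E)-4-methoxybut-3-en-2-one | CO/C=C/C(C)=O | starting material
6 | (E)-1-methoxyhex-1-ene-3,5-dione | CO/C=C/C(=O)CC(C)=O | intermediate
7 | 2-methyl-4H-pyran-4-one | CC1=CC(=O)C=CO1 | intermediate
8 | (Z)-nonadec-10-enylmagnesium bromide | CCCCCCCC/C=C\CCCCCCCCC[Mg]Br | intermediate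
9 | 2-methyl-4-(trimethylsilyloxy)pyrylium trifluoromethanesulfonate | Cc1cc(O[Si](C)(C)C)cc[o+]1.[O-]S(=O)(=O)C(F)(F)F | intermediate
10 | trimethyl({(2R)-6-methyl-2-[(10Z)-nonadec-10-en-1-yl]-2H-pyran-4-yl}oxy)silane | CCCCCCCC/C=C\CCCCCCCCC[C@@H]1C=C(O[Si](C)(C)C)C=C(C)O1 | intermediate
11 | (2R)-6-methyl-2-[(10Z)-nonadec-10-en-1-yl]-2,3-dihydro-4H-pyran-4-one | CCCCCCCC/C=C\CCCCCCCCC[C@@H]1CC(=O)C=C(C)O1 | target

## Step count and risks

Total steps: 4. Longest linear sequence: 3 (steps 1, 2 and 4); step 3 is a one-step branch.

Step 4 (key step, proposed new method). The most likely failure is loss of enantioselectivity through uncatalysed attack of the Grignard reagent on the very electrophilic pyrylium ion. The second is erosion of configuration by ring opening and re-closure of the 2H-pyran adduct before it is hydrolysed; attack at C4 is a lesser concern. The fallback uses known chemistry, sets out from 4 and returns at 11. 8, made from 4 as before, is formylated with N,N-dimethylformamide to (Z)-eicos-11-enal F1. Commercial (E)-4-methoxypent-3-en-2-one F2 is converted with LiN(iPr)2 and Me3SiCl into (E)-4-methoxy-2-(trimethylsilyloxy)penta-1,3-diene F3. A Ti(OiPr)4/BINOL-catalysed Mukaiyama aldol addition of F3 to F1, with the BINOL enantiomer that directs attack to the Si face of the aldehyde, should give after desilylation (2E,6R,16Z)-6-hydroxy-2-methoxypentacosa-2,16-dien-4-one F4. CF3CO2H then closes F4 to 11 with loss of methanol.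

Step 3. The most likely failure is O-acylation of the enolate, or ketene formation from acetyl chloride, in place of C-acylation, together with loss of the small, water-soluble pyranone on work-up. The fallback sets out from 5 and returns at 7. Condensation of 5 at its only enolisable position with N,N-dimethylacetamide dimethyl acetal (toluene, heat) should give (1E,4E)-5-(dimethylamino)-1-methoxyhexa-1,4-dien-3-one F5, a base-free equivalent of 6. Aqueous HCl hydrolyses the enaminone and closes the ring to 7 with loss of dimethylamine and methanol.

Step 1. The most likely failure is incomplete reaction with polymeric formaldehyde and formal formation at the alkoxide stage, with some Wurtz coupling during Grignard formation. The fallback sets out from 1 and returns at 3. 2 is quenched with CO2 to give (Z)-nonadec-10-enoic acid F6, which LiAlH4 in THF reduces to 3 without touching the alkene.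

## Further compounds

F1 | step 4 | (Z)-eicos-11-enal | CCCCCCCC/C=C\CCCCCCCCCC=O
F2 | step 4 | (E)-4-methoxypent-3-en-2-one | CO/C(C)=C/C(C)=O
F3 | step 4 | (E)-4-methoxy-2-(trimethylsilyloxy)penta-1,3-diene | CO/C(C)=C/C(=C)O[Si](C)(C)C
F4 | step 4 | (2E,6R,16Z)-6-hydroxy-2-methoxypentacosa-2,16-dien-4-one | CCCCCCCC/C=C\CCCCCCCCC[C@@H](O)CC(=O)/C=C(\C)OC
F5 | step 3 | (1E,4E)-5-(dimethylamino)-1-methoxyhexa-1,4-dien-3-one | CO/C=C/C(=O)/C=C(\C)N(C)C
F6 | step 1 | (Z)-nonadec-10-enoic acid | CCCCCCCC/C=C\CCCCCCCCC(=O)O
A1 | alternative 1 | (Z)-eicos-11-enal | CCCCCCCC/C=C\CCCCCCCCCC=O
A2 | alternative 1 | (E)-4-methoxy-2-(trimethylsilyloxy)penta-1,3-diene | CO/C(C)=C/C(=C)O[Si](C)(C)C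
A3 | alternative 2 | methyl (Z)-3-oxodocos-13-enoate | CCCCCCCC/C=C\CCCCCCCCCC(=O)CC(=O)OC
A4 | alternative 2 | methyl (3R,13Z)-3-hydroxydocos-13-enoate | CCCCCCCC/C=C\CCCCCCCCC[C@@H](O)CC(=O)OC
A5 | alternative 2 | (6R,16Z)-6-hydroxypentacos-16-en-2-yn-4-one | CCCCCCCC/C=C\CCCCCCCCC[C@@H](O)CC(=O)C#CC
A6 | alternative 3 | 2,6-dimethyl-4H-pyran-4-one | CC1=CC(=O)C=C(C)O1
A7 | alternative 3 | 2-methyl-6-[(Z)-nonadec-10-enyl]-4H-pyran-4-one | CCCCCCCC/C=C\CCCCCCCCCC1=CC(=O)C=C(C)O1
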